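(The numbers in the tables were generated by integration with constants of no real substance; scatter was added.)

In the alpha run the fraction of starting material left falls on a nearly straight line, and in the zeta run it does so until little remains. A loss that is steady in moles per litre is zero order, so you should carry that loss from run to run and turn it into the fraction left of each charge.

| setting | zeta | alpha | flask |
|---|---|---|---|
| starting material | 0.10 M (in portions, 4) | 0.15 M (in portions, 4) | 0.20 M (in portions, 4) |
| second substrate | 1 M | 1 M | 1.00 M |
| free enzyme | 20 µM | 20 µM | 20 µM |
| remark | run made earlier; portions every 2.5 min | run made earlier; portions every 2.5 min | the portions of starting material follow each other after 2.5 min, the first at the start |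
| time |  |  | 2.5 h |

| run | time / min | target / % | starting material / % |
|---|---|---|---|
| zeta | 6.00 | 8.8 | 69.0 |
| zeta | 20.0 | 26.0 | 74.9 |
| zeta | 30.0 | 35.9 | 64.5 |
| zeta | 50.0 | 60.4 | 40.2 |
| zeta | 60.0 | 70.1 | 30.4 |
| zeta | 90.0 | 93.3 | 6.4 |
| alpha | 15.0 | 12.3 | 87.5 |
| alpha | 30.0 | 26.0 | 74.0 |
| alpha | 50.0 | 42.3 | 56.9 |
| alpha | 60.0 | 48.1 | 51.1 |
| alpha | 80.0 | 63.8 | 35.3 |
| alpha | 90.0 | 72.9 | 27.1 |

(scatter of a reading: 1 percentage point)

- amount of target in the flask at 2.5 h, in percent of the starting material charged
- amount of starting material in the flask at 2.5 h, in percent of the starting material charged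
- concentration of first product at 2.5 h, in M



Between 15.0 min and 90.0 min, the alpha run's target rises at a pace that would clear its charge in 124 min. I assume the loss in moles per litre stays the same, so this time grows with the charge. For the flask that gives 165 min, the clearance time: the charge divided by the steady loss. The fraction left is then one minus elapsed time over clearance time.

This line has no slowing in it, so it gives my lower bound: 9.10 % left at 2.5 h. For the upper bound, take the slower zeta stretch from 20.0 min to 60.0 min. Scaled the same way, it clears the flask's charge in 181 min, leaving 17.3 %.

To tighten this, note that the zeta run slowed after 60.0 min. On the flask's scale that point is 15.2 % left. Following the alpha line to there and the zeta tail afterwards, I get 11.2 %.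

The forecast, calling the alpha run “nearly zero order”, gives 11 % left (range 6 % to 20 %), 89 % target and 0.178 M first product. Its central figure lies inside my bracket .

The flask holds 10.4 % of its starting material, 89.6 % target and 0.179 M first product, so it ends above the straight line's 9.10 %.

    starting material + free enzyme ⇌ first complex (K = 26.0 M⁻¹, k = 5800 M⁻¹ s⁻¹)
    first complex → loaded enzyme + first product (k = 4.40 s⁻¹)
    second substrate + loaded enzyme ⇌ second complex (K = 0.430 M⁻¹, k = 660 M⁻¹ s⁻¹)
    second complex → free enzyme + target (k = 5.40 s⁻¹)

In the flask, free enzyme stands at 8.81 % of the catalyst at 1.25 h and at 31.3 % at 2.50 h. Now take the same flask with 5.0 × 10⁻⁶ M of free enzyme, a quarter of the amount. If the loss scales with the enzyme, the clearance time stretches to 660 min and the line leaves 77.3 %; that flask holds 75.3 %.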